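## Retrosynthetic overview

1. Ring locants used throughout: C1 = quaternary carbon (CH2OH and tetraenyl chain), C2 = CH with the 3-hydroxypropyl arm, C3 = alkylidene carbon, C6 = C(CH3)OH. The unit C6(CH3)(OH)–C1–CH2OH is a reduced ester aldol. The only ring, the cyclohexane, is therefore closed at C1–C6 by a SmI2 Reformatsky reaction of a C1 α-bromo ester onto the C6 methyl ketone; C1 needs no configuration beforehand.
2. After ring closure: ester to CH2OH; C1 allyl to aldehyde; Wittig (E-enal); Julia–Kocienski with geranyl sulfone (E,E,E-triene); the enal on the C3 alkylidene is made last with MnO2.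
3. The bromo keto ester comes from allylation and bromination of the ester obtained by conjugate addition of a fully substituted alkenylcopper reagent to an N-enoyl oxazolidinone. The auxiliary sets C2, the only centre made under external control.
4. The alkenyl iodide comes from anti-carbomagnesiation and iodination of the propargylic alcohol made from ketal-protected 5-hexyn-2-one (this fixes the C3 alkene geometry). The enoyl imide comes from butane-1,4-diol by Horner–Wadsworth–Emmons olefination.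

Key step: step 15

Remark: the magnesium-chelate model for cuprate addition to N-enoyl oxazolidinones calls for (R)-4-benzyl-2-oxazolidinone to give the C2 configuration of the target; both primary hydroxyls are carried as tert-butyldiphenylsilyl (TBDPS) ethers so that they outlast the acidic ketal cleavage (TES = triethylsilyl, PT = 1-phenyl-1H-tetrazol-5-yl).

## Route

Step 1
Reactants: 1 5-hexyn-2-one
Product: 2 2-(but-3-yn-1-yl)-2-methyl-1,3-dioxolane
Conditions: HOCH2CH2OH, p-TsOH·H2O (cat.), benzene, reflux, Dean–Stark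
Reagents that add atoms: ethylene glycol, OCCO
Why: Acid-catalysed ketalisation with azeotropic removal of water should mask the methyl ketone for the organometallic and enolate steps that follow.

Step 2
Reactants: 2 2-(but-3-yn-1-yl)-2-methyl-1,3-dioxolane
Product: 4 5-(2-methyl-1,3-dioxolan-2-yl)pent-2-yn-1-ol, via lithium acetylide 3 (not isolated)
Conditions: n-BuLi, THF, −78 °C; (CH2O)n, −78 °C to rt
Reagents that add atoms: formaldehyde (from paraformaldehyde), C=O
Why: Deprotonation of the terminal alkyne and 1,2-addition of the acetylide to formaldehyde (hydroxymethylation) should give the 2-alkyn-1-ol needed for directed carbometalation.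

Step 3
Reactants: 4 5-(2-methyl-1,3-dioxolan-2-yl)pent-2-yn-1-ol
Product: 6 (Z)-3-iodo-2-methyl-5-(2-methyl-1,3-dioxolan-2-yl)pent-2-en-1-ol, via cyclic alkenylmagnesium alkoxide 5 (not isolated)
Conditions: MeMgBr (3.5 equiv), CuI (10 mol %), THF, 0 °C to reflux; I2 (excess), −20 to 0 °C
Reagents that add atoms: methylmagnesium bromide, C[Mg]Br; iodine, II
Why: Copper-catalysed anti-carbomagnesiation of the propargylic alkoxide puts CH3 on the carbon next to CH2O and magnesium on the distal carbon trans to it (five-membered chelate 5), and iodinolysis with retention should fix the tetrasubstituted alkene with I cis to CH2OH and CH3 cis to the ketal chain.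

Step 4
Reactants: 6 (Z)-3-iodo-2-methyl-5-(2-methyl-1,3-dioxolan-2-yl)pent-2-en-1-ol
Product: 7 tert-butyl{[(Z)-3-iodo-2-methyl-5-(2-methyl-1,3-dioxolan-2-yl)pent-2-en-1-yl]oxy}diphenylsilane
Conditions: TBDPSCl, imidazole, DMF, rt
Reagents that add atoms: tert-butyl(chloro)diphenylsilane, CC(C)(C)[Si](Cl)(c1ccccc1)c1ccccc1
Why: Imidazole-promoted silylation of the primary allylic alcohol gives a bulky silyl ether that should resist oxygen-to-carbon silyl migration in the alkenyl metal species and later acid.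

Step 5
Reactants: 8 butane-1,4-diol
Product: 10 4-[(tert-butyldiphenylsilyl)oxy]butan-1-ol, via monosodium butanediolate 9 (not isolated)
Conditions: NaH (1 equiv), THF, 0 °C to rt; TBDPSCl (1 equiv)
Reagents that add atoms: tert-butyl(chloro)diphenylsilane, CC(C)(C)[Si](Cl)(c1ccccc1)c1ccccc1
Why: O-Silylation of the sparingly soluble monosodium alkoxide of a symmetrical diol should stop at monoprotection.

Step 6
Reactants: 10 4-[(tert-butyldiphenylsilyl)oxy]butan-1-ol
Product: 11 4-[(tert-butyldiphenylsilyl)oxy]butanal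
Conditions: TEMPO (10 mol %), PhI(OAc)2, CH2Cl2, rt
Reagents that add atoms: none
Why: TEMPO-catalysed (oxoammonium) oxidation of a primary alcohol stops at the aldehyde and leaves the silyl ether untouched.

Step 7
Reactants: 12 (R)-4-benzyl-2-oxazolidinone
Product: 14 (R)-4-benzyl-3-(2-bromoacetyl)oxazolidin-2-one, via N-lithio oxazolidinone 13 (not isolated)
Conditions: n-BuLi, THF, −78 °C; BrCH2COBr, −78 to 0 °C
Reagents that add atoms: bromoacetyl bromide, O=C(Br)CBr
Why: N-Acylation of the lithiated oxazolidinone takes place at the acyl bromide, the harder and more reactive electrophilic site.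

Step 8
Reactants: 14 (R)-4-benzyl-3-(2-bromoacetyl)oxazolidin-2-one
Product: 15 diethyl {2-[(R)-4-benzyl-2-oxooxazolidin-3-yl]-2-oxoethyl}phosphonate
Conditions: P(OEt)3, toluene, 100 °C
Reagents that add atoms: triethyl phosphite, CCOP(OCC)OCC
Why: Michaelis–Arbuzov reaction of the α-bromo imide (SN2 at carbon, then dealkylation by bromide) should give the phosphonate.

Step 9
Reactants: 11 4-[(tert-butyldiphenylsilyl)oxy]butanal; 15 diethyl {2-[(R)-4-benzyl-2-oxooxazolidin-3-yl]-2-oxoethyl}phosphonate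
Product: 16 (R)-4-benzyl-3-{(E)-6-[(tert-butyldiphenylsilyl)oxy]hex-2-enoyl}oxazolidin-2-one
Conditions: LiCl, i-Pr2NEt, MeCN, rt
Reagents that add atoms: none
Why: Horner–Wadsworth–Emmons olefination under Masamune–Roush conditions (lithium-chelated phosphonate, amine base) should give the E-enoyl imide without harming the imide.

Step 10
Reactants: 7 tert-butyl{[(Z)-3-iodo-2-methyl-5-(2-methyl-1,3-dioxolan-2-yl)pent-2-en-1-yl]oxy}diphenylsilane; 16 (R)-4-benzyl-3-{(E)-6-[(tert-butyldiphenylsilyl)oxy]hex-2-enoyl}oxazolidin-2-one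
Product: 20 (R)-4-benzyl-3-[(S)-6-(TBDPSO)-3-{(Z)-1-(TBDPSO)-2-methyl-5-(2-methyl-1,3-dioxolan-2-yl)pent-2-en-3-yl}hexanoyl]oxazolidin-2-one, via alkenyllithium 17 (not isolated), via alkenylmagnesium bromide 18 (not isolated), via alkenylcopper reagent 19 (not isolated)
Conditions: 7 (1.5 equiv), t-BuLi (2 equiv per iodide), Et2O, −78 °C; MgBr2·OEt2; CuBr·SMe2 (1 equiv per alkenyl), THF/Me2S, −78 to −40 °C; then 16, −78 to −20 °C
Reagents that add atoms: none
Why: Iodine–lithium exchange with retention, transmetalation to magnesium and copper and conjugate addition to the N-enoyl imide, in which magnesium bridges the two imide carbonyls (syn-s-cis enoyl) so that the benzyl group of the (R)-auxiliary screens one face and the alkenyl group enters the β-carbon from the other, should set C2 (S in 20).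

Step 11
Reactants: 20 conjugate adduct (imide)
Product: 21 methyl (S)-6-(TBDPSO)-3-{(Z)-1-(TBDPSO)-2-methyl-5-(2-methyl-1,3-dioxolan-2-yl)pent-2-en-3-yl}hexanoate
Conditions: MeMgBr, MeOH, 0 °C (MeOMgBr formed in the flask)
Reagents that add atoms: methanol, CO
Why: Transesterification of the α-unbranched imide by bromomagnesium methoxide at the exocyclic carbonyl should release the methyl ester and the intact auxiliary, and C2 is not α to a carbonyl and cannot epimerise.

Step 12
Reactants: 21 methyl ester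
Product: 23 methyl (2RS,3S)-2-allyl-6-(TBDPSO)-3-{(Z)-1-(TBDPSO)-2-methyl-5-(2-methyl-1,3-dioxolan-2-yl)pent-2-en-3-yl}hexanoate, via lithium ester enolate 22 (not isolated)
Conditions: LiN(i-Pr)2, THF, −78 °C; allyl bromide, DMPU, −78 to −20 °C
Reagents that add atoms: allyl bromide, C=CCBr
Why: C-Alkylation (SN2) of the lithium ester enolate with a reactive allylic halide installs the three-carbon handle, and the new α-centre needs no control because it is erased in step 15.

Step 13
Reactants: 23 α-allyl ester (both C1 epimers)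
Product: 25 methyl (2RS,3R)-2-allyl-2-bromo-6-(TBDPSO)-3-{(Z)-1-(TBDPSO)-2-methyl-5-(2-methyl-1,3-dioxolan-2-yl)pent-2-en-3-yl}hexanoate, via lithium ester enolate 24 (not isolated)
Conditions: LiN(i-Pr)2, THF/DMPU, −78 to −40 °C; CBr4, −78 °C
Reagents that add atoms: carbon tetrabromide, BrC(Br)(Br)Br
Why: Electrophilic α-bromination of the fully substituted ester enolate by bromine transfer from CBr4 should give the tertiary bromide without touching the alkenes (the descriptor at C2 changes to R by priority only).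

Step 14
Reactants: 25 α-bromo ester ketal
Product: 26 methyl (2RS,3R)-2-allyl-2-bromo-6-(TBDPSO)-3-[(Z)-1-(TBDPSO)-2-methyl-6-oxohept-2-en-3-yl]hexanoate
Conditions: PPTS, acetone/H2O (10:1), 55 °C
Reagents that add atoms: water, O
Why: Mild acid-catalysed ketal hydrolysis frees the methyl ketone, while the TBDPS ethers and the tertiary α-bromo ester (no ionisation next to a carbonyl) should survive.

Step 15
Reactants: 26 α-bromo keto ester (both C1 epimers)
Product: 28 methyl (1R,2S,6R)-1-allyl-2-hydroxy-2-methyl-6-[3-(TBDPSO)propyl]-5-[(Z)-1-(TBDPSO)propan-2-ylidene]cyclohexane-1-carboxylate, via samarium ester enolate 27 (not isolated)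
Conditions: SmI2 (2.5 equiv), THF, −78 °C, slow addition of 26; to −20 °C; aq. NH4Cl
Reagents that add atoms: none
Why: Two equivalents of SmI2 (divalent samarium) reduce the tertiary C–Br bond by two single-electron transfers to the trivalent samarium ester enolate 27, in which the C1 configuration of both epimers is erased, and this enolate adds to the C6 methyl ketone in an intramolecular Reformatsky reaction, the closest known type being the SmI2-promoted cyclisation of α-halo esters onto ketones. The cyclohexane closes in the 6-(enolexo)-exo-trig mode through a chair in which trivalent samarium bridges the enolate oxygen and the ketone oxygen, so the ester carbon at C1 and the oxygen at C6 should end up cis. The C2 arm is expected to sit pseudo-axial, because an equatorial arm would be eclipsed (allylic 1,3-strain) by the CH2OSi group on the tetrasubstituted C3 alkene and by the enolate. The ketone should then turn its oxygen and not its methyl group toward the syn-axial arm, which places the ester carbon equatorial on the face of the arm and the allyl group axial on the other face. C1 (quaternary) and C6 (tertiary carbinol) are thus both set relative to C2, with CO2Me, OH and the C2 arm on one ring face as the target requires. The step needs reduction of the bromide ahead of the ketone, secured by the much more easily reduced α-bromo ester at −78 °C without HMPA, and bond formation ahead of protonation, secured by the six-membered intramolecular closure to a product that has no α-hydrogen and cannot dehydrate.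

Step 16
Reactants: 28 cyclic β-hydroxy ester
Product: 29 (1S,2S,3R)-2-allyl-2-(hydroxymethyl)-1-methyl-3-[3-(TBDPSO)propyl]-4-[(Z)-1-(TBDPSO)propan-2-ylidene]cyclohexan-1-ol
Conditions: LiAlH4, THF, 0 °C
Reagents that add atoms: none
Why: Hydride reduction of the hindered ester to the primary alcohol at 0 °C should outrun retro-aldol cleavage of the aluminium alkoxide and leaves silyl ethers and alkenes untouched.

Step 17
Reactants: 29 1,3-diol
Product: 30 bis-TES ether of 29 (TES on the C1 CH2O and on the C6 oxygen)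
Conditions: TESOTf (3 equiv), 2,6-lutidine, CH2Cl2, −78 °C to rt
Reagents that add atoms: triethylsilyl trifluoromethanesulfonate, CC[Si](CC)(CC)OS(=O)(=O)C(F)(F)F
Why: Silylation with the silyl triflate is reactive enough for the neopentyl primary and the hindered tertiary hydroxyl, and it should prevent six-membered lactol formation with the aldehyde made in step 19.

Step 18
Reactants: 30 bis-TES ether
Product: 32 primary alcohol (30 with the C1 allyl group turned into 3-hydroxypropyl), via B-alkyl-9-BBN borane 31 (not isolated)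
Conditions: 9-BBN, THF, 0 °C to rt; NaOH, H2O2, 0 °C
Reagents that add atoms: hydrogen peroxide, OO
Why: Hydroboration–oxidation with the bulky 9-BBN should add anti-Markovnikov to the monosubstituted alkene only, the tetrasubstituted alkene being inert.

Step 19
Reactants: 32 primary alcohol
Product: 33 aldehyde (3-oxopropyl group at C1)
Conditions: Dess–Martin periodinane, pyridine, CH2Cl2, 0 °C to rt
Reagents that add atoms: none
Why: Buffered Dess–Martin oxidation converts the primary alcohol into the aldehyde without cleaving the TES ethers.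

Step 20
Reactants: 33 aldehyde
Product: 34 enal ((E)-4-methyl-5-oxopent-3-en-1-yl group at C1)
Conditions: Ph3P=C(CH3)CHO, toluene, 90 °C
Reagents that add atoms: 2-(triphenylphosphoranylidene)propanal, CC(C=O)=P(c1ccccc1)(c1ccccc1)c1ccccc1
Why: Wittig reaction with the stabilised formyl ylide should give the trisubstituted E-enal under thermodynamic control of the oxaphosphetane pathway.

Step 21
Reactants: 35 geraniol
Product: 36 5-{[(E)-3,7-dimethylocta-2,6-dien-1-yl]sulfanyl}-1-phenyl-1H-tetrazole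
Conditions: 1-phenyl-1H-tetrazole-5-thiol, PPh3, DIAD, THF, 0 °C
Reagents that add atoms: 1-phenyl-1H-tetrazole-5-thiol, Sc1nnnn1-c1ccccc1
Why: Mitsunobu thioetherification proceeds by SN2 at the primary allylic carbon without allylic transposition, so the E-alkene is kept.

Step 22
Reactants: 36 geranyl PT sulfide
Product: 37 5-{[(E)-3,7-dimethylocta-2,6-dien-1-yl]sulfonyl}-1-phenyl-1H-tetrazole
Conditions: (NH4)6Mo7O24·4H2O (cat.), 30 % H2O2, EtOH, 0 °C to rt
Reagents that add atoms: hydrogen peroxide, OO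
Why: Molybdate-catalysed peroxide oxidation should take sulfur to the sulfone faster than it epoxidises the trisubstituted alkenes.

Step 23
Reactants: 34 enal; 37 geranyl PT sulfone
Product: 39 fully silylated tetraene ((3E,5E,7E)-4,8,12-trimethyltrideca-3,5,7,11-tetraen-1-yl group at C1), via potassium sulfonyl carbanion 38 (not isolated)
Conditions: 37, KN(SiMe3)2, THF, −78 °C; then 34, −78 °C to rt
Reagents that add atoms: none
Why: Julia–Kocienski olefination (addition, Smiles rearrangement, loss of SO2 and tetrazolone) with the PT sulfone and a potassium counter-ion should favour the new E-alkene and complete the triene.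

Step 24
Reactants: 39 fully silylated tetraene
Product: 40 (1S,2S,3R)-2-(hydroxymethyl)-3-(3-hydroxypropyl)-4-[(Z)-1-hydroxypropan-2-ylidene]-1-methyl-2-[(3E,5E,7E)-4,8,12-trimethyltrideca-3,5,7,11-tetraen-1-yl]cyclohexan-1-ol
Conditions: Bu4NF (excess), THF, rt
Reagents that add atoms: none
Why: Fluoride-mediated desilylation should remove both TBDPS and both TES groups under non-acidic conditions that spare the triene.

Step 25
Reactants: 40 tetraol
Product: 41 (Z)-2-[(2R,3S,4S)-4-hydroxy-3-(hydroxymethyl)-2-(3-hydroxypropyl)-4-methyl-3-[(3E,5E,7E)-4,8,12-trimethyltrideca-3,5,7,11-tetraen-1-yl]cyclohexylidene]propanal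
Conditions: MnO2 (excess), CH2Cl2, rt
Reagents that add atoms: none
Why: MnO2 oxidises only the allylic alcohol, leaving the two saturated primary and the tertiary hydroxyls, and its neutral conditions should keep the geometry of the tetrasubstituted enal and the configuration at C2.

## Compound list

1 | 5-hexyn-2-one | CC(=O)CCC#C | starting material
2 | 2-(but-3-yn-1-yl)-2-methyl-1,3-dioxolane | CC1(CCC#C)OCCO1 | intermediate
3 | lithium acetylide of 2 | [Li]C#CCCC1(C)OCCO1 | intermediate
4 | 5-(2-methyl-1,3-dioxolan-2-yl)pent-2-yn-1-ol | OCC#CCCC1(C)OCCO1 | intermediate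
5 | cyclic alkenylmagnesium alkoxide (five-membered C=C–Mg–O–CH2 chelate; CH3 on the carbon next to CH2O) | CC1=C(CCC2(C)OCCO2)[Mg]OC1 | intermediate
6 | (Z)-3-iodo-2-methyl-5-(2-methyl-1,3-dioxolan-2-yl)pent-2-en-1-ol | OC/C(C)=C(\I)CCC1(C)OCCO1 | intermediate
7 | tert-butyl{[(Z)-3-iodo-2-methyl-5-(2-methyl-1,3-dioxolan-2-yl)pent-2-en-1-yl]oxy}diphenylsilane | CC(C)(C)[Si](c1ccccc1)(c1ccccc1)OC/C(C)=C(\I)CCC1(C)OCCO1 | intermediate
8 | butane-1,4-diol | OCCCCO | starting material
9 | monosodium butane-1,4-diolate | [Na]OCCCCO | intermediate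
10 | 4-[(tert-butyldiphenylsilyl)oxy]butan-1-ol | OCCCCO[Si](c1ccccc1)(c1ccccc1)C(C)(C)C | intermediate
11 | 4-[(tert-butyldiphenylsilyl)oxy]butanal | O=CCCCO[Si](c1ccccc1)(c1ccccc1)C(C)(C)C | intermediate
12 | (R)-4-benzyl-2-oxazolidinone | O=C1N[C@H](Cc2ccccc2)CO1 | starting material
13 | N-lithio derivative of 12 | [Li]N1[C@H](Cc2ccccc2)COC1=O | intermediate
14 | (R)-4-benzyl-3-(2-bromoacetyl)oxazolidin-2-one | O=C(CBr)N1[C@H](Cc2ccccc2)COC1=O | intermediate
15 | diethyl {2-[(R)-4-benzyl-2-oxooxazolidin-3-yl]-2-oxoethyl}phosphonate | CCOP(=O)(CC(=O)N1[C@H](Cc2ccccc2)COC1=O)OCC | intermediate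
16 | (R)-4-benzyl-3-{(E)-6-[(tert-butyldiphenylsilyl)oxy]hex-2-enoyl}oxazolidin-2-one | O=C(/C=C/CCCO[Si](c1ccccc1)(c1ccccc1)C(C)(C)C)N1[C@H](Cc2ccccc2)COC1=O | intermediate
17 | alkenyllithium from 7 (Li in place of I, geometry retained) | CC(C)(C)[Si](c1ccccc1)(c1ccccc1)OC/C(C)=C(\[Li])CCC1(C)OCCO1 | intermediate
18 | alkenylmagnesium bromide from 17 | CC(C)(C)[Si](c1ccccc1)(c1ccccc1)OC/C(C)=C(\[Mg]Br)CCC1(C)OCCO1 | intermediate
19 | alkenylcopper reagent (as its MgBr2 complex) | CC(C)(C)[Si](c1ccccc1)(c1ccccc1)OC/C(C)=C(\[Cu])CCC1(C)OCCO1 | intermediate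
20 | (R)-4-benzyl-3-[(S)-6-(TBDPSO)-3-{(Z)-1-(TBDPSO)-2-methyl-5-(2-methyl-1,3-dioxolan-2-yl)pent-2-en-3-yl}hexanoyl]oxazolidin-2-one | O=C(C[C@H](CCCO[Si](c1ccccc1)(c1ccccc1)C(C)(C)C)/C(=C(/C)CO[Si](c1ccccc1)(c1ccccc1)C(C)(C)C)CCC1(C)OCCO1)N1[C@H](Cc2ccccc2)COC1=O | intermediate
21 | methyl (S)-6-(TBDPSO)-3-{(Z)-1-(TBDPSO)-2-methyl-5-(2-methyl-1,3-dioxolan-2-yl)pent-2-en-3-yl}hexanoate | COC(=O)C[C@H](CCCO[Si](c1ccccc1)(c1ccccc1)C(C)(C)C)/C(=C(/C)CO[Si](c1ccccc1)(c1ccccc1)C(C)(C)C)CCC1(C)OCCO1 | intermediate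
22 | lithium enolate of 21 | COC(O[Li])=C[C@H](CCCO[Si](c1ccccc1)(c1ccccc1)C(C)(C)C)/C(=C(/C)CO[Si](c1ccccc1)(c1ccccc1)C(C)(C)C)CCC1(C)OCCO1 | intermediate
23 | methyl (2RS,3S)-2-allyl-6-(TBDPSO)-3-{(Z)-1-(TBDPSO)-2-methyl-5-(2-methyl-1,3-dioxolan-2-yl)pent-2-en-3-yl}hexanoate | COC(=O)C(CC=C)[C@H](CCCO[Si](c1ccccc1)(c1ccccc1)C(C)(C)C)/C(=C(/C)CO[Si](c1ccccc1)(c1ccccc1)C(C)(C)C)CCC1(C)OCCO1 | intermediate
24 | lithium enolate of 23 | COC(O[Li])=C(CC=C)[C@H](CCCO[Si](c1ccccc1)(c1ccccc1)C(C)(C)C)/C(=C(/C)CO[Si](c1ccccc1)(c1ccccc1)C(C)(C)C)CCC1(C)OCCO1 | intermediate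
25 | methyl (2RS,3R)-2-allyl-2-bromo-6-(TBDPSO)-3-{(Z)-1-(TBDPSO)-2-methyl-5-(2-methyl-1,3-dioxolan-2-yl)pent-2-en-3-yl}hexanoate | COC(=O)C(Br)(CC=C)[C@H](CCCO[Si](c1ccccc1)(c1ccccc1)C(C)(C)C)/C(=C(/C)CO[Si](c1ccccc1)(c1ccccc1)C(C)(C)C)CCC1(C)OCCO1 | intermediate
26 | methyl (2RS,3R)-2-allyl-2-bromo-6-(TBDPSO)-3-[(Z)-1-(TBDPSO)-2-methyl-6-oxohept-2-en-3-yl]hexanoate (key-step precursor) | COC(=O)C(Br)(CC=C)[C@H](CCCO[Si](c1ccccc1)(c1ccccc1)C(C)(C)C)/C(=C(/C)CO[Si](c1ccccc1)(c1ccccc1)C(C)(C)C)CCC(C)=O | intermediate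
27 | diiodosamarium ester enolate of 26 (trivalent samarium) | COC(O[Sm](I)I)=C(CC=C)[C@H](CCCO[Si](c1ccccc1)(c1ccccc1)C(C)(C)C)/C(=C(/C)CO[Si](c1ccccc1)(c1ccccc1)C(C)(C)C)CCC(C)=O | intermediate
28 | methyl (1R,2S,6R)-1-allyl-2-hydroxy-2-methyl-6-[3-(TBDPSO)propyl]-5-[(Z)-1-(TBDPSO)propan-2-ylidene]cyclohexane-1-carboxylate (key-step product; ring locants of the overview: C1 R, C2 R, C6 S) | C=CC[C@@]1(C(=O)OC)[C@H](CCCO[Si](c2ccccc2)(c2ccccc2)C(C)(C)C)/C(=C(/C)CO[Si](c2ccccc2)(c2ccccc2)C(C)(C)C)CC[C@]1(C)O | intermediate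
29 | (1S,2S,3R)-2-allyl-2-(hydroxymethyl)-1-methyl-3-[3-(TBDPSO)propyl]-4-[(Z)-1-(TBDPSO)propan-2-ylidene]cyclohexan-1-ol | C=CC[C@@]1(CO)[C@H](CCCO[Si](c2ccccc2)(c2ccccc2)C(C)(C)C)/C(=C(/C)CO[Si](c2ccccc2)(c2ccccc2)C(C)(C)C)CC[C@]1(C)O | intermediate
30 | bis-TES ether of 29 (TES on the C1 CH2O and on the C6 oxygen) | C=CC[C@@]1(CO[Si](CC)(CC)CC)[C@H](CCCO[Si](c2ccccc2)(c2ccccc2)C(C)(C)C)/C(=C(/C)CO[Si](c2ccccc2)(c2ccccc2)C(C)(C)C)CC[C@]1(C)O[Si](CC)(CC)CC | intermediate
31 | B-alkyl-9-borabicyclo[3.3.1]nonane from 30 (boron on the terminal carbon of the former allyl group) | C(CC[C@@]1(CO[Si](CC)(CC)CC)[C@H](CCCO[Si](c2ccccc2)(c2ccccc2)C(C)(C)C)/C(=C(/C)CO[Si](c2ccccc2)(c2ccccc2)C(C)(C)C)CC[C@]1(C)O[Si](CC)(CC)CC)B1C2CCCC1CCC2 | intermediate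
32 | primary alcohol: 30 with 3-hydroxypropyl in place of allyl at C1 | OCCC[C@@]1(CO[Si](CC)(CC)CC)[C@H](CCCO[Si](c2ccccc2)(c2ccccc2)C(C)(C)C)/C(=C(/C)CO[Si](c2ccccc2)(c2ccccc2)C(C)(C)C)CC[C@]1(C)O[Si](CC)(CC)CC | intermediate
33 | aldehyde: 3-oxopropyl group at C1 | O=CCC[C@@]1(CO[Si](CC)(CC)CC)[C@H](CCCO[Si](c2ccccc2)(c2ccccc2)C(C)(C)C)/C(=C(/C)CO[Si](c2ccccc2)(c2ccccc2)C(C)(C)C)CC[C@]1(C)O[Si](CC)(CC)CC | intermediate
34 | enal: (E)-4-methyl-5-oxopent-3-en-1-yl group at C1 | O=C/C(C)=C/CC[C@@]1(CO[Si](CC)(CC)CC)[C@H](CCCO[Si](c2ccccc2)(c2ccccc2)C(C)(C)C)/C(=C(/C)CO[Si](c2ccccc2)(c2ccccc2)C(C)(C)C)CC[C@]1(C)O[Si](CC)(CC)CC | intermediate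
35 | geraniol | CC(C)=CCC/C(C)=C/CO | starting material
36 | 5-{[(E)-3,7-dimethylocta-2,6-dien-1-yl]sulfanyl}-1-phenyl-1H-tetrazole | CC(C)=CCC/C(C)=C/CSc1nnnn1-c1ccccc1 | intermediate
37 | 5-{[(E)-3,7-dimethylocta-2,6-dien-1-yl]sulfonyl}-1-phenyl-1H-tetrazole | CC(C)=CCC/C(C)=C/CS(=O)(=O)c1nnnn1-c1ccccc1 | intermediate
38 | potassium α-sulfonyl carbanion of 37 | CC(C)=CCC/C(C)=C/[CH-]S(=O)(=O)c1nnnn1-c1ccccc1.[K+] | intermediate
39 | fully silylated tetraene: (3E,5E,7E)-4,8,12-trimethyltrideca-3,5,7,11-tetraen-1-yl group at C1, two TBDPS and two TES ethers | CC(C)=CCC/C(C)=C/C=C/C(C)=C/CC[C@@]1(CO[Si](CC)(CC)CC)[C@H](CCCO[Si](c2ccccc2)(c2ccccc2)C(C)(C)C)/C(=C(/C)CO[Si](c2ccccc2)(c2ccccc2)C(C)(C)C)CC[C@]1(C)O[Si](CC)(CC)CC | intermediate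
40 | (1S,2S,3R)-2-(hydroxymethyl)-3-(3-hydroxypropyl)-4-[(Z)-1-hydroxypropan-2-ylidene]-1-methyl-2-[(3E,5E,7E)-4,8,12-trimethyltrideca-3,5,7,11-tetraen-1-yl]cyclohexan-1-ol | CC(C)=CCC/C(C)=C/C=C/C(C)=C/CC[C@@]1(CO)[C@H](CCCO)/C(=C(/C)CO)CC[C@]1(C)O | intermediate
41 | (Z)-2-[(2R,3S,4S)-4-hydroxy-3-(hydroxymethyl)-2-(3-hydroxypropyl)-4-methyl-3-[(3E,5E,7E)-4,8,12-trimethyltrideca-3,5,7,11-tetraen-1-yl]cyclohexylidene]propanal | CC(C)=CCC/C(C)=C/C=C/C(C)=C/CC[C@@]1(CO)[C@H](CCCO)/C(=C(/C)C=O)CC[C@]1(C)O | target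

## Step count and risks

Total step count: 25.
Longest linear sequence: 18 steps (steps 1–4, 10–20, 23–25).

Steps most likely to fail:

1. Step 15 (key step). The samarium enolate may be protonated, or the bromide eliminated, before the congested C1–C6 bond between two fully substituted carbons forms. The ketone may also be met on the wrong enolate face, so that C1 and C6 come out epimeric relative to C2. The fallback sets out from 21 and comes back at 28; it closes the ring before the quaternary centre exists and sets C1 afterwards. α-Bromination of 21 (LiN(i-Pr)2, then CBr4) would give the secondary bromo ester F1. Ketal hydrolysis (PPTS, acetone/H2O) would give the bromo keto ester F2. SmI2 in THF at −78 °C would close the less hindered ring to the β-hydroxy ester F3, which carries hydrogen at C1. Fráter–Seebach allylation of the dianion of F3 (LiN(i-Pr)2, 2.2 equiv, then allyl bromide, DMPU) should bring the allyl group in anti to the C6 alkoxide and to the C2 arm, which is the arrangement of 28.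

2. Step 10. Transfer of the fully substituted alkenyl group from copper may be sluggish, the silyl group may migrate from oxygen to carbon in the alkenyllithium, and facial selectivity may erode if the magnesium chelate is not maintained. The fallback sets out from 7 and 11 and comes back at 21; it replaces auxiliary control by catalyst control and also saves the methanolysis. Iodine–lithium exchange on 7 and quenching with 2-isopropoxy-4,4,5,5-tetramethyl-1,3,2-dioxaborolane would give the alkenyl pinacol boronate F4. Wittig reaction of 11 with Ph3P=CHCO2Me would give methyl (E)-6-[(tert-butyldiphenylsilyl)oxy]hex-2-enoate F5. Hayashi–Miyaura addition of F4 to F5 ([Rh(cod)Cl]2, BINAP, KOH, dioxane/H2O) should give 21 directly; the BINAP enantiomer that delivers the S-configured centre is to be identified in a test reaction.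

3. Step 23. E-selectivity may be incomplete when an allylic sulfonyl anion meets an enal, and the metalated sulfone may self-condense. The fallback sets out from 34 and comes back at 39; it forms the neighbouring single bond of the triene by cross-coupling with retention at both partners. Takai iodo-olefination of 34 (CrCl2, CHI3, THF, 0 °C) would give the (1E,3E)-dienyl iodide F6. 6-Methylhept-5-en-1-yne F7 would be made from commercial 6-methylhept-5-en-2-one through the enol phosphate (LiN(i-Pr)2, ClP(O)(OEt)2; then LiN(i-Pr)2). Carboalumination of F7 (AlMe3, Cp2ZrCl2 cat., CH2Cl2) would give the (E)-alkenylalane F8 by syn addition. Negishi coupling of F8 with F6 (Pd(PPh3)4, ZnCl2, THF) should give 39.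

## Further compounds

F1 | step 15 | methyl (2RS,3R)-2-bromo-6-(TBDPSO)-3-{(Z)-1-(TBDPSO)-2-methyl-5-(2-methyl-1,3-dioxolan-2-yl)pent-2-en-3-yl}hexanoate | COC(=O)C(Br)[C@H](CCCO[Si](c1ccccc1)(c1ccccc1)C(C)(C)C)/C(=C(/C)CO[Si](c1ccccc1)(c1ccccc1)C(C)(C)C)CCC1(C)OCCO1
F2 | step 15 | methyl (2RS,3R)-2-bromo-6-(TBDPSO)-3-[(Z)-1-(TBDPSO)-2-methyl-6-oxohept-2-en-3-yl]hexanoate | COC(=O)C(Br)[C@H](CCCO[Si](c1ccccc1)(c1ccccc1)C(C)(C)C)/C(=C(/C)CO[Si](c1ccccc1)(c1ccccc1)C(C)(C)C)CCC(C)=O
F3 | step 15 | methyl 2-hydroxy-2-methyl-6-[3-(TBDPSO)propyl]-5-[(Z)-1-(TBDPSO)propan-2-ylidene]cyclohexane-1-carboxylate (28 without the allyl group; C2 and C6 as in 28, C1 either epimer) | COC(=O)C1[C@H](CCCO[Si](c2ccccc2)(c2ccccc2)C(C)(C)C)/C(=C(/C)CO[Si](c2ccccc2)(c2ccccc2)C(C)(C)C)CC[C@]1(C)O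
F4 | step 10 | alkenyl pinacol boronate (7 with 4,4,5,5-tetramethyl-1,3,2-dioxaborolan-2-yl in place of iodine, geometry retained) | CC(C)(C)[Si](c1ccccc1)(c1ccccc1)OC/C(C)=C(\B1OC(C)(C)C(C)(C)O1)CCC1(C)OCCO1
F5 | step 10 | methyl (E)-6-[(tert-butyldiphenylsilyl)oxy]hex-2-enoate | COC(=O)/C=C/CCCO[Si](c1ccccc1)(c1ccccc1)C(C)(C)C
F6 | step 23 | (1E,3E)-dienyl iodide (34 with CHO replaced by (E)-CH=CHI) | I/C=C/C(C)=C/CC[C@@]1(CO[Si](CC)(CC)CC)[C@H](CCCO[Si](c2ccccc2)(c2ccccc2)C(C)(C)C)/C(=C(/C)CO[Si](c2ccccc2)(c2ccccc2)C(C)(C)C)CC[C@]1(C)O[Si](CC)(CC)CC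
F7 | step 23 | 6-methylhept-5-en-1-yne | C#CCCC=C(C)C
F8 | step 23 | [(E)-2,6-dimethylhepta-1,5-dien-1-yl]dimethylalane | C[Al](C)/C=C(\C)CCC=C(C)C
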